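Remark (assumption): the SMILES is read literally, so the γ-lactone is trans-fused to the 1,2-dioxane (16S,17R; H-16 anti to the methyl on C17) and C14 is R; (+)-larixol is taken as a purchasable starting material.

## Structural features

The target is a C25 sesterterpenoid methyl ester; numbering used throughout: C1–C10 trans-decalin (ring A C1–C5/C10, ring B C5–C10), side chain C11–C19, C20 methyl on C17, C21 methylene on C13, C22 methyl on C8, C23 ester carbon on C4, C24 methyl on C4, C25 methyl on C10. Rings A and B carry six stereocentres: C4 (quaternary, CO2Me α-equatorial, CH3 β-axial), C5 (H α), C6 (OH α, equatorial), C8 (OH α, CH3 β), C9 (chain β) and C10 (CH3 β); the 6α-OH and the C23 ester are peri to each other and form a latent 23,6-lactone. C9 is joined through C11–C12 to C13, a 1,1-disubstituted alkene that bears the allylic peroxy carbon C14. Ring C is a 1,2-dioxane (C14, C15, C16, C17, O, O) fused along C16–C17 to ring D, a γ-lactone (O–C16, C17–C18–C19=O); C14 is R, C16 is S and C17 is R, so H-16 and the C20 methyl are anti, the lactone is trans-fused, and the alkenyl group on C14 is cis to C18 and trans to O16. Fragile groups are the O–O bond (reductants, low-valent metals, phosphines), the allylic C14–H next to the peroxide (base-induced Kornblum–DeLaMare cleavage), the β-peroxy lactone (E1cB opening to a butenolide), the tertiary 8-OH, and the 6-OH/C23 ester pair. The real difficulty is rings C and D: three stereocentres insulated from the decalin by C11–C13, an allylic peroxide, and a trans ring fusion that a peroxide conjugate addition to a butenolide cannot deliver. The key step exploits that O16 and the peroxide oxygen on C17 are anti across C16–C17 and that C14 is the 1,4-partner of C17: this is the pattern left by anti opening of an E-16,17-epoxide at C17 by one end of H2O2 and SN2 alkylation of the other end at C14.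

## Logic of the disconnections

29 from 28: the two O–Si bonds at O6 and O8 are cut. The silyl ethers are needed only to keep the ring B hydroxyls out of the oxidation and sulfonylation steps. The demand is a fluoride source that is not basic, because the β-peroxy lactone and the allylic C14–H do not tolerate base.

28 from 25 (key step, through 26 and 27): the two C–O bonds of the peroxide bridge (C17–O and C14–O) and the lactone bond O16–C19 are cut. In one sentence: H2O2 is stitched as an O–O linchpin between C17 and C14 of open-chain 25 by two inversions, and the O16 hydroxyl set free in the first of them closes ring D. The cut is made there because each of the three stereocentres then becomes the outcome of a stereospecific event (C16 retained, C17 and C14 inverted) and the trans fusion follows from anti epoxide opening. The gain is that rings C and D disappear into an acyclic chain with one epoxide and one sulfonate. The demand is attack of H2O2 at the tertiary C17 only, an allylic sulfonate that survives the acidic first stage, and ring closure under SN2 conditions without a strong base.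

25 from 24 and 24 from 23: the S–O bond of the mesylate and the two C–O bonds of the epoxide are cut. The epoxide is placed on an E-trisubstituted alkene because this is the best substrate class for ketone-catalysed asymmetric epoxidation, and the reagent, not the remote decalin, sets C16 and C17. The demand is chemoselectivity for the trisubstituted C16=C17 alkene over the 1,1-disubstituted C13=C21 alkene and a pH at which the β,γ-epoxy ester does not open by E1cB.

23 from 22, 22 from 21, 21 from 20 and 7: the C14–H bond (hydride) and the C13–C14 bond are cut. C13–C14 is the only bond whose formation brings the exocyclic methylene, the carbinol and the whole C14–C19 chain together in one step from a methyl ketone derivative. The gain is a convergent union of a decalin (C1–C13, C21–C25) with a six-carbon aldehyde. The demand is a mild alkenyl–aldehyde coupling that tolerates esters and a skipped alkene, and a reagent-controlled reduction, since the coupling cannot be steered by the decalin.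

20 from 18 (through 19) and 18 from 17: the enol O–S bond and the two O–Si bonds are cut. The methyl ketone C13(=O)–C21H3 already holds C13 and the future methylene C21. The demand is kinetic enolisation toward the methyl group.

17 from 15 (through 16), 15 from 13 (through 14) and 13 from 12: the ester O–CH3 bond, the lactone carbonyl oxygen and the O6–C23 bond are cut. The C23 ester and the 6α-OH are peri, so C23 can be oxidised by the oxygen on C6 through a six-membered hydrogen transfer. The gain is that the C4 quaternary stereocentre and the 6α-OH are taken from a gem-dimethyl carbinol of the chiral pool. The demand is that O6 is the only free hydroxyl in 12 and that only the equatorial C23 methyl lies within reach.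

12 from 10 (through 11), 10 from 9 and 9 from 8: the ketal C–O bonds are cut, the two vinyl carbons C14 and C15 of the starting diterpene are restored, and the C8–O bond is cut back to the exocyclic alkene. All ring A/B carbons, C5, C6, C9, C10 and C11–C13 with C21 come from 8. The demand is α-face attack at C8 and an oxidative cleavage that spares the secondary 6-OH.

7 from 6, 6 from 3 and 4 (through 5), 3 from 1 (through 2): the aldehyde is taken back to the alcohol, the C17–C18 bond is cut, and the C17–I and C16–H bonds are cut. A syn hydrometalation of a methyl alkyne fixes the E geometry that later decides the trans ring fusion. The demand is retention of geometry and no migration of the alkene into conjugation.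

## Other disconnections considered

Alternative 1: the first idea is the biomimetic one, cutting C14–O and C17–O as a Schenck ene reaction followed by a peroxy-Michael addition. Forward, singlet oxygen would convert the 13E-alkene butenolide A1 into the allylic hydroperoxide A2, and base would close ring C by 6-exo-trig addition to the butenolide. The plan is rejected on structure: the four-atom tether C15–C14–O–O can reach C17 only on the butenolide face that carries C15 (closure on the other face would need a dihedral near 150° in a six-membered transition state), so the product would be the cis-fused 17-epimer A3 and not 29. In addition the ene step has no element that controls C14, and it can also abstract hydrogen from C15 or C12.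

Alternative 2: cut both peroxide C–O bonds as a [4+2] cycloaddition of singlet oxygen to the (14E,16E)-triene acid A4, giving the 3,6-dihydro-1,2-dioxine A5, then lactonise onto C15=C16 (iodolactonisation and deiodination). The cis relation of the C14 alkenyl group and C18 requires the C20 methyl to point inside the s-cis diene, which should slow the cycloaddition in favour of ene reactions at the cross-conjugated C13=C21 unit. Nothing in A4 distinguishes the two diene faces, so both configurations of the peroxide unit are expected. The later removal of iodine would pass through a C15 radical β to the O–O bond, which should fragment. The chosen plan has one more stereocentre-setting step before the key step but none after it.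

Alternative 3: cut C12–C13 and join a finished peroxy-lactone vinyl bromide A6 to the decalin alkylborane A8 (from the 9-vinyl decalin A7) by a B-alkyl Suzuki coupling. This is the most convergent plan, but C14–O in A6 is an allylic leaving group, and after oxidative addition a β-leaving group, for zerovalent palladium. The aqueous base of the coupling is also expected to trigger Kornblum–DeLaMare cleavage at C14–H and retro-Michael opening of the β-peroxy lactone. A6 would need the same peroxide annulation on a less suitable 2-bromoallyl sulfonate, and A7 requires removal of one more carbon from the natural C13 ketone. Keeping the peroxide for the last C–O bond-forming step avoids all metal-mediated chemistry in its presence.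

Key step: step 17

## Steps

Step 1
Reactants: 1 pent-3-yn-1-ol
Product: 3 (E)-4-iodopent-3-en-1-ol, via alkenylzirconocene 2 (not isolated)
Conditions: Cp2Zr(H)Cl (2.3 equiv), THF, rt to 40 °C; then I2, 0 °C
Reagents that add atoms: iodine, II
Why: Hydrozirconation–iodination: Zr–H adds syn, the excess hydride equilibrates zirconium to the less hindered methyl-bearing carbon (2), and iodinolysis with retention should give the E iodide with H and I cis.

Step 2
Reactants: 3 (E)-4-iodopent-3-en-1-ol; 4 methyl bromoacetate
Product: 6 methyl (E)-6-hydroxy-3-methylhex-3-enoate, via Reformatsky reagent 5 (not isolated)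
Conditions: Zn dust, TMSCl (cat.), THF, rt (forms 5, 3 equiv); then 3, Pd(PPh3)4 (5 mol%), THF–DMPU, 50 °C
Reagents that add atoms: none
Why: Negishi-type cross-coupling of a vinyl iodide with a zinc ester enolate; oxidative addition and reductive elimination at palladium retain the alkene geometry, and the neutral medium should leave the β,γ-unsaturated ester out of conjugation.

Step 3
Reactants: 6 methyl (E)-6-hydroxy-3-methylhex-3-enoate
Product: 7 methyl (E)-3-methyl-6-oxohex-3-enoate
Conditions: Dess–Martin periodinane, pyridine, CH2Cl2, 0 °C; used at once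
Reagents that add atoms: none
Why: Dess–Martin oxidation of a primary homoallylic alcohol; the pyridine buffer and immediate use should prevent migration of the skipped alkene into conjugation with the aldehyde.

Step 4
Reactants: 8 (+)-larixol
Product: 9 larixol 8α-spiroepoxide (epoxide on C8/C22)
Conditions: mCPBA (1.05 equiv), NaHCO3, CH2Cl2, 0 °C
Reagents that add atoms: 3-chloroperoxybenzoic acid, O=C(OO)c1cccc(Cl)c1
Why: Prilezhaev epoxidation; the 1,1-disubstituted exocyclic alkene is far more nucleophilic than the vinyl group, and attack anti to the axial C25 methyl should place the epoxide oxygen α on C8.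

Step 5
Reactants: 9 larixol 8α-spiroepoxide
Product: 10 (13S)-labd-14-ene-6α,8α,13-triol
Conditions: LiAlH4, THF, 0 °C to reflux
Reagents that add atoms: none
Why: Hydride opens the spiro-epoxide at its primary carbon C22 (SN2), which turns it into the axial 8β-methyl and leaves the 8α tertiary alcohol without touching C8.

Step 6
Reactants: 10 (13S)-labd-14-ene-6α,8α,13-triol
Product: 12 cyclic methyl ketal (8α,13-epoxy-13β-methoxy) with free 6α-OH, via hydroxy ketone 11 (not isolated)
Conditions: K2OsO4·2H2O (2 mol%), NaIO4 (4 equiv), 2,6-lutidine, dioxane–H2O, rt; extraction; then PPTS (cat.), MeOH, 3 Å sieves, rt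
Reagents that add atoms: methanol, CO
Why: Lemieux–Johnson cleavage: dihydroxylation of the vinyl group and two periodate cleavages (C14–C15, then the α-hydroxy aldehyde at C13–C14) leave methyl ketone 11 without oxidising the 6-OH; in acidic methanol the 8α-OH closes onto the ketone to the six-membered mixed ketal (methoxy axial, anomeric), which masks both the tertiary alcohol and the ketone for the next step.

Step 7
Reactants: 12 cyclic methyl ketal with free 6α-OH
Product: 13 6α,23-ether (tetrahydrofuran across C4–C5–C6) of the ketal
Conditions: PhI(OAc)2, I2, cyclohexane–CH2Cl2, visible light, rt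
Reagents that add atoms: none
Why: Suárez hypoiodite reaction: the 6α-alkoxyl radical abstracts hydrogen from the peri, equatorial C23 methyl through a six-membered transition state, and iodine transfer followed by ring closure gives the tetrahydrofuran; the axial C24, C25 and C22 methyls are out of reach of the equatorial oxygen, which is what fixes the C4 configuration.

Step 8
Reactants: 13 6α,23-ether of the ketal
Product: 15 23,6α-lactone with 8α-OH and C13 methyl ketone, via lactone ketal 14 (not isolated)
Conditions: RuCl3·3H2O (5 mol%), NaIO4, CCl4–MeCN–H2O, rt; then 1 M HCl, THF, rt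
Reagents that add atoms: sodium periodate, [Na+].[O-]I(=O)(=O)=O; water, O
Why: RuO4 oxidises the ether CH2 (C23) in preference to the ether CH (C6) to give the γ-lactone 14, and dilute acid then hydrolyses the mixed ketal back to the hydroxy ketone.

Step 9
Reactants: 15 23,6α-lactone hydroxy ketone
Product: 17 methyl 6α,8α-dihydroxy-13-oxo ester (C23 methyl ester), via potassium carboxylate 16 (not isolated)
Conditions: KOH, MeOH–H2O, 65 °C; evaporation; then MeI, DMF, rt
Reagents that add atoms: potassium hydroxide, [K+].[OH-]; iodomethane, CI
Why: Saponification of the strained peri lactone and SN2 methylation of the carboxylate; no acid is used, so the free 6α-OH should not close back onto C23.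

Step 10
Reactants: 17 methyl 6α,8α-dihydroxy-13-oxo ester
Product: 18 6,8-bis-O-triethylsilyl ether of 17
Conditions: TESOTf (3 equiv), 2,6-lutidine, CH2Cl2, −78 to 0 °C
Reagents that add atoms: triethylsilyl trifluoromethanesulfonate, CC[Si](CC)(CC)OS(=O)(=O)C(F)(F)F
Why: Silyl triflate protection of the secondary and the tertiary alcohol; with both masked, C14–OH will later be the only hydroxyl in the molecule.

Step 11
Reactants: 18 6,8-bis-O-triethylsilyl ether of 17
Product: 20 vinyl triflate (C13=C21 with OTf on C13), via lithium enolate 19 (not isolated)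
Conditions: LiN(i-Pr)2, THF, −78 °C; then PhNTf2, −78 to 0 °C
Reagents that add atoms: N-phenylbis(trifluoromethanesulfonimide), O=S(=O)(N(c1ccccc1)S(=O)(=O)C(F)(F)F)C(F)(F)F
Why: Kinetic deprotonation of the methyl ketone at the methyl group and O-triflation of enolate 19; the C23 ester has no α-hydrogen and is shielded by the quaternary C4.

Step 12
Reactants: 20 vinyl triflate; 7 methyl (E)-3-methyl-6-oxohex-3-enoate
Product: 21 allylic alcohol (both C14 epimers)
Conditions: CrCl2 (4 equiv), NiCl2 (2 mol%), DMF–THF, rt
Reagents that add atoms: none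
Why: Nozaki–Hiyama–Kishi coupling (nickel-catalysed, chromium-mediated addition of a vinyl triflate to an aldehyde) forms C13–C14 under neutral conditions that tolerate both esters, the silyl ethers and the skipped alkene; C14 is formed without control and is corrected in steps 13 and 14.

Step 13
Reactants: 21 allylic alcohol (both C14 epimers)
Product: 22 enone (C14 ketone, C13=C21)
Conditions: Dess–Martin periodinane, pyridine, CH2Cl2, 0 °C; used at once
Reagents that add atoms: none
Why: Dess–Martin oxidation of an allylic alcohol; buffered, cold and non-basic conditions should keep the C16=C17 alkene from moving into conjugation.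

Step 14
Reactants: 22 enone
Product: 23 (14S)-allylic alcohol
Conditions: (R)-2-methyl-CBS-oxazaborolidine (0.5 equiv), catecholborane, toluene, −78 °C
Reagents that add atoms: none
Why: Corey–Bakshi–Shibata reduction: the α-branched alkenyl group acts as the large substituent and the allylic CH2 as the small one, so the (R)-catalyst should deliver hydride to give the 14S carbinol; catecholborane at −78 °C avoids hydroboration and 1,4-reduction.

Step 15
Reactants: 23 (14S)-allylic alcohol
Product: 24 (14S,16S,17S)-epoxy alcohol
Conditions: ent-Shi ketone (L-fructose-derived, 0.3 equiv), KHSO5 (as Oxone), K2CO3, Bu4NHSO4, Na2B4O7 buffer, MeCN–CH2(OMe)2–H2O, 0 °C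
Reagents that add atoms: potassium peroxymonosulfate, [K+].[O-]S(=O)(=O)OO
Why: Shi epoxidation: the chiral dioxirane epoxidises the E-trisubstituted alkene through the spiro transition state, the L-series catalyst giving the (16S,17S)-epoxide; the electron-poorer 1,1-disubstituted C13=C21 alkene is a poor substrate and should remain.

Step 16
Reactants: 24 (14S,16S,17S)-epoxy alcohol
Product: 25 (14S,16S,17S)-epoxy mesylate
Conditions: MsCl, Et3N, CH2Cl2, −40 °C; cold work-up, used crude
Reagents that add atoms: methanesulfonyl chloride, CS(=O)(=O)Cl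
Why: Sulfonylation through the sulfene with retention at C14; the only free hydroxyl is the one on C14.

Step 17
Reactants: 25 (14S,16S,17S)-epoxy mesylate
Product: 28 6,8-bis-O-triethylsilyl ether of the target, via hydroperoxy alcohol 26 (not isolated), via dioxane hydroxy ester 27 (not isolated)
Conditions: H2O2 (anhydrous, in Et2O, excess), H3PMo12O40 (5 mol%), Et2O, 0 °C; cold water wash; i-Pr2NEt, CH2Cl2, −20 to 0 °C; NaH2PO4 wash; CSA (cat.), CH2Cl2, rt
Reagents that add atoms: hydrogen peroxide, OO
Why: Three known reaction types are telescoped: acid-catalysed perhydrolysis of a trisubstituted epoxide, in which H2O2 attacks the tertiary carbon C17 anti to the breaking C–O bond (inversion) and leaves O16 as a hydroxyl on an untouched C16 (26); O-alkylation of the new hydroperoxide by the secondary sulfonate at C14 (6-exo-tet, SN2, 14S to 14R), modelled on the cyclisation of hydroperoxy sulfonates to 1,2-dioxanes (27); and acid-catalysed 5-exo-trig lactonisation of the γ-hydroxy ester (28). Ring C closes on the open chain, where a chair with the alkenyl group equatorial is available, and ring D closes last across the O16/C18 pair, so the trans fusion follows from anti opening of the E-derived epoxide and not from a facial preference. C17 is set by epoxide geometry plus inversion, C16 by the Shi epoxidation (retained), C14 by the CBS carbinol plus inversion, and none depends on the remote decalin. The step needs attack at C17 and not C16 (tertiary against secondary under acid; ester participation would need a four-membered or a 5-endo closure), a mesylate that survives the cold, base-free first stage, removal of excess H2O2 before the amine is added so that only the tethered hydroperoxide is alkylated, and a hindered weak base so that the β-peroxy ester is not opened by E1cB.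

Step 18
Reactants: 28 6,8-bis-O-triethylsilyl ether of the target
Product: 29 target CNP0162504.1
Conditions: HF·pyridine, pyridine, THF, 0 °C to rt
Reagents that add atoms: none
Why: Desilylation with a non-basic fluoride source; basic fluoride is avoided because the allylic C14–H and the β-peroxy lactone are base-sensitive, and no stereocentre is touched.

## Compound list

1 | pent-3-yn-1-ol | CC#CCCO | starting material
2 | (E)-alkenylzirconocene chloride, O-zirconated | C/C(=C\CCO[Zr](Cl)(C1C=CC=C1)C1C=CC=C1)[Zr](Cl)(C1C=CC=C1)C1C=CC=C1 | intermediate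
3 | (E)-4-iodopent-3-en-1-ol | OCC/C=C(\C)I | intermediate
4 | methyl bromoacetate | COC(=O)CBr | starting material
5 | bromo(2-methoxy-2-oxoethyl)zinc (Reformatsky reagent) | COC(=O)C[Zn]Br | intermediate
6 | methyl (E)-6-hydroxy-3-methylhex-3-enoate | OCC/C=C(\C)CC(=O)OC | intermediate
7 | methyl (E)-3-methyl-6-oxohex-3-enoate | O=CC/C=C(\C)CC(=O)OC | intermediate
8 | (+)-larixol | C=C[C@@](C)(O)CC[C@@H]1[C@@]2(C)CCCC(C)(C)[C@@H]2[C@@H](O)CC1=C | starting material
9 | larixol 8α-spiroepoxide | C=C[C@@](C)(O)CC[C@@H]1[C@@]2(C)CCCC(C)(C)[C@@H]2[C@@H](O)C[C@@]13OC3 | intermediate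
10 | (13S)-labd-14-ene-6α,8α,13-triol | C=C[C@@](C)(O)CC[C@@H]1[C@@]2(C)CCCC(C)(C)[C@@H]2[C@@H](O)C[C@@]1(C)O | intermediate
11 | 6α,8α-dihydroxy C13 methyl ketone | CC(=O)CC[C@@H]1[C@@]2(C)CCCC(C)(C)[C@@H]2[C@@H](O)C[C@@]1(C)O | intermediate
12 | cyclic methyl ketal (8α,13-epoxy-13β-methoxy), 6α-OH free | CO[C@]1(C)CC[C@@H]2[C@@]3(C)CCCC(C)(C)[C@@H]3[C@@H](O)C[C@@]2(C)O1 | intermediate
13 | 6α,23-ether of ketal 12 | CO[C@]1(C)CC[C@@H]2[C@@]3(C)CCC[C@@](C)(CO4)[C@@H]3[C@@H]4C[C@@]2(C)O1 | intermediate
14 | 23,6α-lactone methyl ketal | CO[C@]1(C)CC[C@@H]2[C@@]3(C)CCC[C@@](C)(C(=O)O4)[C@@H]3[C@@H]4C[C@@]2(C)O1 | intermediate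
15 | 23,6α-lactone, 8α-OH, C13 methyl ketone | CC(=O)CC[C@@H]1[C@@]2(C)CCC[C@@](C)(C(=O)O3)[C@@H]2[C@@H]3C[C@@]1(C)O | intermediate
16 | potassium 6α,8α-dihydroxy-13-oxo-23-carboxylate | CC(=O)CC[C@@H]1[C@@]2(C)CCC[C@@](C)(C(=O)[O-])[C@@H]2[C@@H](O)C[C@@]1(C)O.[K+] | intermediate
17 | methyl 6α,8α-dihydroxy-13-oxo ester (C23 methyl ester) | CC(=O)CC[C@@H]1[C@@]2(C)CCC[C@@](C)(C(=O)OC)[C@@H]2[C@@H](O)C[C@@]1(C)O | intermediate
18 | 6,8-bis-O-triethylsilyl ether of 17 | CC(=O)CC[C@@H]1[C@@]2(C)CCC[C@@](C)(C(=O)OC)[C@@H]2[C@@H](O[Si](CC)(CC)CC)C[C@@]1(C)O[Si](CC)(CC)CC | intermediate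
19 | lithium enolate of 18 (C13=C21) | C=C(O[Li])CC[C@@H]1[C@@]2(C)CCC[C@@](C)(C(=O)OC)[C@@H]2[C@@H](O[Si](CC)(CC)CC)C[C@@]1(C)O[Si](CC)(CC)CC | intermediate
20 | vinyl triflate (OTf on C13) | C=C(OS(=O)(=O)C(F)(F)F)CC[C@@H]1[C@@]2(C)CCC[C@@](C)(C(=O)OC)[C@@H]2[C@@H](O[Si](CC)(CC)CC)C[C@@]1(C)O[Si](CC)(CC)CC | intermediate
21 | allylic alcohol, both C14 epimers | C=C(CC[C@@H]1[C@@]2(C)CCC[C@@](C)(C(=O)OC)[C@@H]2[C@@H](O[Si](CC)(CC)CC)C[C@@]1(C)O[Si](CC)(CC)CC)C(O)C/C=C(\C)CC(=O)OC | intermediate
22 | enone (C14 ketone) | C=C(CC[C@@H]1[C@@]2(C)CCC[C@@](C)(C(=O)OC)[C@@H]2[C@@H](O[Si](CC)(CC)CC)C[C@@]1(C)O[Si](CC)(CC)CC)C(=O)C/C=C(\C)CC(=O)OC | intermediate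
23 | (14S)-allylic alcohol | C=C(CC[C@@H]1[C@@]2(C)CCC[C@@](C)(C(=O)OC)[C@@H]2[C@@H](O[Si](CC)(CC)CC)C[C@@]1(C)O[Si](CC)(CC)CC)[C@@H](O)C/C=C(\C)CC(=O)OC | intermediate
24 | (14S,16S,17S)-epoxy alcohol | C=C(CC[C@@H]1[C@@]2(C)CCC[C@@](C)(C(=O)OC)[C@@H]2[C@@H](O[Si](CC)(CC)CC)C[C@@]1(C)O[Si](CC)(CC)CC)[C@@H](O)C[C@@H]3O[C@@]3(C)CC(=O)OC | intermediate
25 | (14S,16S,17S)-epoxy mesylate | C=C(CC[C@@H]1[C@@]2(C)CCC[C@@](C)(C(=O)OC)[C@@H]2[C@@H](O[Si](CC)(CC)CC)C[C@@]1(C)O[Si](CC)(CC)CC)[C@@H](OS(C)(=O)=O)C[C@@H]3O[C@@]3(C)CC(=O)OC | intermediate
26 | (14S,16S,17R)-17-hydroperoxy-16-hydroxy mesylate | C=C(CC[C@@H]1[C@@]2(C)CCC[C@@](C)(C(=O)OC)[C@@H]2[C@@H](O[Si](CC)(CC)CC)C[C@@]1(C)O[Si](CC)(CC)CC)[C@@H](OS(C)(=O)=O)C[C@H](O)[C@](C)(OO)CC(=O)OC | intermediate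
27 | (14R,16S,17R)-1,2-dioxane hydroxy ester | C=C(CC[C@@H]1[C@@]2(C)CCC[C@@](C)(C(=O)OC)[C@@H]2[C@@H](O[Si](CC)(CC)CC)C[C@@]1(C)O[Si](CC)(CC)CC)[C@H]3C[C@H](O)[C@@](C)(CC(=O)OC)OO3 | intermediate
28 | 6,8-bis-O-triethylsilyl ether of the target | C=C(CC[C@@H]1[C@@]2(C)CCC[C@@](C)(C(=O)OC)[C@@H]2[C@@H](O[Si](CC)(CC)CC)C[C@@]1(C)O[Si](CC)(CC)CC)[C@H]3C[C@@H]4OC(=O)C[C@@]4(C)OO3 | intermediate
29 | CNP0162504.1 | C=C(CC[C@@H]1[C@@]2(C)CCC[C@@](C)(C(=O)OC)[C@@H]2[C@@H](O)C[C@@]1(C)O)[C@H]1C[C@@H]2OC(=O)C[C@@]2(C)OO1 | target

## Step count and least certain steps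

Total: 18 steps. Longest linear sequence: 15 steps (steps 4 to 18, from 8); the aldehyde 7 is made in a 3-step branch (steps 1 to 3) and joined in step 12.

Step 17 (key step). The most likely failures are ionisation of the allylic mesylate during the acidic perhydrolysis or during ring closure, which would replace the SN2 inversion at C14 by capture of an allyl cation; attack of residual H2O2 on the mesylate; and lactonisation before the peroxide ring has closed, which would force the slower closure across a trans-disubstituted lactone and give elimination of the mesylate time to compete. The fallback reverses the order of the two C–O bond formations and removes the sulfonate before any acid is used. It sets out from 23: mesylation gives the allylic mesylate F1, which is displaced at once by 2-methoxyprop-2-yl hydroperoxide with CsOH in DMF (SN2, inversion) to give the 14R peroxyketal F2. Epoxidation with the ent-Shi ketone as in step 15 gives the epoxy peroxyketal F3. PPTS in CH2Cl2–MeOH unmasks the epoxy hydroperoxide F4 in the flask, and CSA then promotes 6-endo opening of the epoxide at the tertiary C17 (inversion). This gives 27, where the route is rejoined; 27 lactonises to 28 under the same acid.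

Step 7. The 6α-alkoxyl radical may undergo β-scission of C5–C6 (a tertiary radical flanked by two quaternary carbons is released) faster than it abstracts hydrogen from C23, or the ketal may be lost under the acetic acid that is formed. The fallback replaces the radical hydrogen transfer by a directed C–H silylation and sets out from 12: Et2SiH2 with [Ir(cod)OMe]2 gives the diethylhydridosilyl ether F5. [Rh(cod)Cl]2 with Xantphos and norbornene closes the oxasilinane F6 by silylation of the C23 methyl. Tamao–Fleming oxidation (H2O2, KHCO3, KF) gives the 6α,23-diol F7, and TEMPO with PhI(OAc)2 oxidises F7 to lactone ketal 14, where the route is rejoined before the acid hydrolysis of step 8.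

Step 14. The skipped enone 22 may isomerise into conjugation or be reduced with low facial discrimination, because the two ketone substituents differ less than in a typical CBS substrate. The fallback sets C14 in the C–C bond-forming event and bypasses steps 13 and 14: from 20 and 7, a catalytic asymmetric nickel/chromium coupling (CrCl2 bound to a chiral oxazoline–sulfonamide ligand, NiCl2·(2,9-dimethyl-1,10-phenanthroline), Mn, Cp2ZrCl2, LiCl, MeCN) would give 23 directly, the ligand enantiomer being chosen for the 14S carbinol; this fallback makes no new compound F0.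

## Further compounds

F1 | step 17 | (14S)-allylic mesylate of 23, alkene intact | C=C(CC[C@@H]1[C@@]2(C)CCC[C@@](C)(C(=O)OC)[C@@H]2[C@@H](O[Si](CC)(CC)CC)C[C@@]1(C)O[Si](CC)(CC)CC)[C@@H](OS(C)(=O)=O)C/C=C(\C)CC(=O)OC
F2 | step 17 | (14R)-2-methoxyprop-2-yl peroxide (peroxyketal) | C=C(CC[C@@H]1[C@@]2(C)CCC[C@@](C)(C(=O)OC)[C@@H]2[C@@H](O[Si](CC)(CC)CC)C[C@@]1(C)O[Si](CC)(CC)CC)[C@H](OOC(C)(C)OC)C/C=C(\C)CC(=O)OC
F3 | step 17 | (14R,16S,17S)-epoxy peroxyketal | C=C(CC[C@@H]1[C@@]2(C)CCC[C@@](C)(C(=O)OC)[C@@H]2[C@@H](O[Si](CC)(CC)CC)C[C@@]1(C)O[Si](CC)(CC)CC)[C@H](OOC(C)(C)OC)C[C@@H]3O[C@@]3(C)CC(=O)OC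
F4 | step 17 | (14R,16S,17S)-epoxy hydroperoxide | C=C(CC[C@@H]1[C@@]2(C)CCC[C@@](C)(C(=O)OC)[C@@H]2[C@@H](O[Si](CC)(CC)CC)C[C@@]1(C)O[Si](CC)(CC)CC)[C@H](OO)C[C@@H]3O[C@@]3(C)CC(=O)OC
F5 | step 7 | 6α-O-diethylhydridosilyl ether of 12 | CO[C@]1(C)CC[C@@H]2[C@@]3(C)CCCC(C)(C)[C@@H]3[C@@H](O[SiH](CC)CC)C[C@@]2(C)O1
F6 | step 7 | oxasilinane (SiEt2 bridging O6 and C23) | CO[C@]1(C)CC[C@@H]2[C@@]3(C)CCC[C@@](C)(C[Si](CC)(CC)O4)[C@@H]3[C@@H]4C[C@@]2(C)O1
F7 | step 7 | 6α,23-diol of the cyclic methyl ketal | CO[C@]1(C)CC[C@@H]2[C@@]3(C)CCC[C@@](C)(CO)[C@@H]3[C@@H](O)C[C@@]2(C)O1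
F0 | step 14 | none | none
A1 | alternative 1 | 13E-ene (16S)-19,16-butenolide | C/C(CC[C@@H]1[C@@]2(C)CCC[C@@](C)(C(=O)OC)[C@@H]2[C@@H](O)C[C@@]1(C)O)=C\C[C@@H]1OC(=O)C=C1C
A2 | alternative 1 | C14 allylic hydroperoxide of the butenolide (both C14 epimers) | C=C(CC[C@@H]1[C@@]2(C)CCC[C@@](C)(C(=O)OC)[C@@H]2[C@@H](O)C[C@@]1(C)O)C(OO)C[C@@H]1OC(=O)C=C1C
A3 | alternative 1 | cis-fused (16S,17S) 17-epimer of the target | C=C(CC[C@@H]1[C@@]2(C)CCC[C@@](C)(C(=O)OC)[C@@H]2[C@@H](O)C[C@@]1(C)O)[C@H]1C[C@@H]2OC(=O)C[C@]2(C)OO1
A4 | alternative 2 | (14E,16E)-13(21),14,16-trienoic acid | C=C(CC[C@@H]1[C@@]2(C)CCC[C@@](C)(C(=O)OC)[C@@H]2[C@@H](O)C[C@@]1(C)O)/C=C/C=C(\C)CC(=O)O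
A5 | alternative 2 | 3,6-dihydro-1,2-dioxine acid (14R,17R) | C=C(CC[C@@H]1[C@@]2(C)CCC[C@@](C)(C(=O)OC)[C@@H]2[C@@H](O)C[C@@]1(C)O)[C@H]1C=C[C@@](C)(CC(=O)O)OO1
A6 | alternative 3 | 1-bromovinyl peroxy-lactone (14R,16S,17R) | C=C(Br)[C@H]1C[C@@H]2OC(=O)C[C@@]2(C)OO1
A7 | alternative 3 | 9-vinyl decalin diol ester | C=C[C@@H]1[C@@]2(C)CCC[C@@](C)(C(=O)OC)[C@@H]2[C@@H](O)C[C@@]1(C)O
A8 | alternative 3 | B-alkyl-9-borabicyclo[3.3.1]nonane from A7 | C1CCC2CCCC1B2CC[C@@H]1[C@@]2(C)CCC[C@@](C)(C(=O)OC)[C@@H]2[C@@H](O)C[C@@]1(C)O
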